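The autumn run is the midnight run with 0.120 M of L added at the start, so the gap between the two flasks follows what becomes of L that is already there.

| flask | E | G | L | time |
|---|---|---|---|---|
| midnight | 0.250 M | 0.0200 M |  |  |
| dawn | 0.150 M | 0.0200 M |  |  |
| autumn | 0.250 M | 0.0200 M | 0.120 M |  |
| dusk | 0.250 M | 0.0300 M |  |  |
| winter | 0.250 M | 0.0200 M |  | 360 s |

- midnight run (time / s: [L] / M): 4.8: 0.0075; 7.6: 0.0142; 12: 0.0284; 19: 0.0498; 30: 0.0780; 48: 0.1161; 76: 0.1508; 120: 0.1737
- dawn run (time / s: [L] / M): 4.8: 0.0046; 7.6: 0.0090; 12: 0.0157; 19: 0.0301; 30: 0.0467; 48: 0.0706; 76: 0.0924; 120: 0.1048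
- autumn run (time / s: [L] / M): 4.8: 0.1261; 7.6: 0.1324; 12: 0.1443; 19: 0.1641; 30: 0.1916; 48: 0.2232; 76: 0.2512; 120: 0.2628
- dusk run (time / s: [L] / M): 4.8: 0.0097; 7.6: 0.0225; 12: 0.0426; 19: 0.0708; 30: 0.1080; 48: 0.1486; 76: 0.1805; 120: 0.1921

(scatter of a reading: 0.001 M)

1. how the opening rate goes with [G] round the charge of the midnight run: the exponent of the rate at two percent of E gone to L
2. how the opening rate goes with [E] round the charge of the midnight run: the exponent of the rate at two percent of E gone to L (one fixed amount of L, the same in the runs compared)
3. L in the winter run at 360 s, as a share of the E charged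

- Overall: E -> L, with G as catalyst.
- Constant volume, constant temperature.
- An order is taken over about fifteen percent of the charge, up and down.

Does L level off, or is it being lost? At 120 s the autumn excess over the midnight run has shrunk to 0.0891 M. As a fraction per second this is 0.00237 s⁻¹ up to 48 s and 0.00256 s⁻¹ after it. The later fraction is no smaller than the earlier one, so we read a steady loss and not a gap closing on a balance. We call the whole-stretch figure the loss constant of L, the fraction of L lost per second: 0.00248 s⁻¹.

How fast is L made? At 120 s L in the dawn run stands at 69.9% of its charge and L in the midnight run at 69.5%, so we take the fraction of E going per second as the same for both charges, pseudo-first-order at fixed G. In the midnight run between 30 s and 48 s, the slope of L plus the loss, divided by the charge minus L, gives a formation constant of 0.0154 s⁻¹. That divisor still counts as E the L already lost, about 0.00691 M by 48 s, so this constant is a low reading.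

What does the winter run, the midnight recipe left longer, hold at 360 s? We join the two ends: the share of L is the formation constant over the difference of the constants, times the difference of the two decay factors. By then hardly any E is left, and our reckoning gives 48.3%, give or take about 2.3 percentage points from the scatter. We leave out the opening lag: L is already rising at 4.8 s, far shorter than the 403 s lifetime of L.

The forecast gives 0.75 for G, 0.75 for E and 75.5%, higher than our share. Its reading of the flattening: “That suggests a reversible reaction, perhaps with slow catalyst decay.”

The flask gives 0.66 for G, 0.67 for E and 50.5% in the winter run.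

    Jy + E → L + Jy (0.7630 M⁻¹ s⁻¹)
    L → Qe (0.002360 s⁻¹)
    G → Jy (0.2500 s⁻¹)

L passes on to Qe in a step of its own. At the loss constant, the winter run at 360 s is shedding 3.13 × 10⁻⁴ M s⁻¹ of L. The dusk run has 1.50 times the G, so we scale the formation constant to 0.0231 s⁻¹. With the same loss constant this gives 0.190 M at 120 s, and the dusk reading there is 0.1921 M.

The data are calculated with made-up constants, and the scatter is random.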